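## Retrosynthetic overview

1. Target ⇐ oxirane formed last (peracid on the 1(10)-Z-alkene), after acylation of the 8-OH; rings are made in the order ten-membered carbocycle → γ-lactone → oxirane.
2. Carbocycle and lactone ⇐ one acyclic Z-enal carrying a Baylis–Hillman diol, closed at C6–C7 (the farnesyl C1–C10 bond made by germacrene cyclase): the C7=C11 π-system, as an umpoled π-allyl (allylindium), attacks C6, C13 becomes the exocyclic methylene, and O6 then lactonises on C12.
3. Acyclic chain ⇐ C7–C11 by Morita–Baylis–Hillman reaction with methyl acrylate; C2–C3 by α-selective allylbarium addition to a Z-enal, with C3 set by CBS reduction.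
4. Building blocks: (Z)-3-iodobut-2-en-1-ol (from 2-butyn-1-ol) plus (S)-glycidol (sets C8); 3-methylfuran-2(5H)-one supplies both the C3–C6 enal and the ester side chain.

Assumption: the SMILES is read literally (4Z-alkene, cis-fused 12,6-lactone, cis-1,10-epoxide, (1R,3S,6S,7R,8R,10S)); positions are given in germacrane numbering (C1–C15).

## Route

Step 1
Reactants: 1 2-butyn-1-ol
Product: 3 (Z)-3-iodobut-2-en-1-ol, via cyclic alkenylaluminate 2 (not isolated)
Conditions: NaAlH2(OCH2CH2OMe)2, THF, 0 → 25 °C; then I2, THF, −78 → 0 °C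
Reagents that add atoms: iodine, II
Why: Hydroxyl-directed trans-hydroalumination of the propargylic alcohol places aluminium on C3 cis to the CH2O group, and iododealumination with retention gives only the Z vinyl iodide.

Step 2
Reactants: 4 (S)-glycidol
Product: 5 (R)-triethyl(oxiran-2-ylmethoxy)silane
Conditions: Et3SiCl, imidazole, CH2Cl2, 0 °C
Reagents that add atoms: chlorotriethylsilane, CC[Si](Cl)(CC)CC
Why: Simple O-silylation that leaves the stereocentre (future C8) untouched; the descriptor changes from S to R only through the priority rules.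

Step 3
Reactants: 3 (Z)-3-iodobut-2-en-1-ol; 5 (R)-triethyl(oxiran-2-ylmethoxy)silane
Product: 7 (2R,4Z)-4-methyl-1-(triethylsilyloxy)hex-4-ene-2,6-diol, via dilithiated butenol 6 (not isolated)
Conditions: n-BuLi (1.0 equiv), Et2O, −78 °C; t-BuLi (2.1 equiv), −78 °C; then 5, BF3·OEt2, −78 °C
Reagents that add atoms: none
Why: Iodine–lithium exchange with retention of the Z geometry, then BF3-promoted SN2 opening of the terminal epoxide at its CH2, forms C9–C10; C8 (R) is carried over unchanged from glycidol.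

Step 4
Reactants: 7 (2R,4Z)-4-methyl-1-(triethylsilyloxy)hex-4-ene-2,6-diol
Product: 8 (2R,4Z)-6-chloro-4-methyl-1-(triethylsilyloxy)hex-4-en-2-ol
Conditions: N-chlorosuccinimide, Me2S, CH2Cl2, −20 → 0 °C
Reagents that add atoms: N-chlorosuccinimide, O=C1CCC(=O)N1Cl
Why: Corey–Kim chlorination converts only the primary allylic alcohol (SN2 on the alkoxysulfonium salt), leaving the secondary alcohol and the alkene geometry intact.

Step 5
Reactants: 8 (2R,4Z)-6-chloro-4-methyl-1-(triethylsilyloxy)hex-4-en-2-ol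
Product: 9 (2R,4Z)-6-chloro-4-methyl-1,2-bis(triethylsilyloxy)hex-4-ene
Conditions: Et3SiOTf, 2,6-lutidine, CH2Cl2, −78 °C
Reagents that add atoms: triethylsilyl trifluoromethanesulfonate, CC[Si](CC)(CC)OS(=O)(=O)C(F)(F)F
Why: Silylation of the C8 hydroxyl with a non-nucleophilic base that does not displace the allylic chloride.

Step 6
Reactants: 10 3-methylfuran-2(5H)-one
Product: 12 (Z)-4-(tert-butyldimethylsilyloxy)-N-methoxy-N,2-dimethylbut-2-enamide, via hydroxy Weinreb amide 11 (not isolated)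
Conditions: MeNH(OMe)·HCl, i-PrMgCl, THF, −20 → 0 °C; then t-BuMe2SiCl, imidazole (cat.), 0 → 25 °C
Reagents that add atoms: N,O-dimethylhydroxylamine hydrochloride, CNOC.Cl; tert-butyldimethylsilyl chloride, CC(C)(C)[Si](C)(C)Cl
Why: Weinreb aminolysis of the butenolide, whose ring fixes the Z geometry, followed by silylation of the magnesium alkoxide in the same flask before it can relactonise.

Step 7
Reactants: 12 (Z)-4-(tert-butyldimethylsilyloxy)-N-methoxy-N,2-dimethylbut-2-enamide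
Product: 13 (Z)-4-(tert-butyldimethylsilyloxy)-2-methylbut-2-enal
Conditions: i-Bu2AlH, THF, −78 °C
Reagents that add atoms: none
Why: Weinreb amide reduction stops at the chelated hemiaminal, so the Z-enal is released only on cold work-up and is used at once.

Step 8
Reactants: 9 (2R,4Z)-6-chloro-4-methyl-1,2-bis(triethylsilyloxy)hex-4-ene; 13 (Z)-4-(tert-butyldimethylsilyloxy)-2-methylbut-2-enal
Product: 15 (2Z,4RS,6Z,9R)-1-(tert-butyldimethylsilyloxy)-3,7-dimethyl-9,10-bis(triethylsilyloxy)deca-2,6-dien-4-ol, via allylbarium chloride 14 (not isolated)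
Conditions: Rieke barium (zerovalent Ba, from BaI2 and lithium biphenylide), THF, −78 °C; then 13, −78 °C
Reagents that add atoms: none
Why: Allylbarium carbonyl allylation occurs at the α-carbon in a 1,2-sense with retention of the allylic Z geometry, forming C2–C3 as the linear homoallylic alcohol; C3 forms as a mixture and is corrected in steps 9 and 10.

Step 9
Reactants: 15 (2Z,4RS,6Z,9R)-1-(tert-butyldimethylsilyloxy)-3,7-dimethyl-9,10-bis(triethylsilyloxy)deca-2,6-dien-4-ol
Product: 16 (2Z,6Z,9R)-1-(tert-butyldimethylsilyloxy)-3,7-dimethyl-9,10-bis(triethylsilyloxy)deca-2,6-dien-4-one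
Conditions: MnO2 (activated, 20 equiv), CH2Cl2, 25 °C
Reagents that add atoms: none
Why: Neutral MnO2 allylic oxidation gives the enone without moving the skipped C1=C10 alkene into conjugation.

Step 10
Reactants: 16 (2Z,6Z,9R)-1-(tert-butyldimethylsilyloxy)-3,7-dimethyl-9,10-bis(triethylsilyloxy)deca-2,6-dien-4-one
Product: 17 (2Z,4S,6Z,9R)-1-(tert-butyldimethylsilyloxy)-3,7-dimethyl-9,10-bis(triethylsilyloxy)deca-2,6-dien-4-ol
Conditions: (R)-2-methyl-CBS-oxazaborolidine [(3aR)-1-methyl-3,3-diphenyltetrahydro-1H,3H-pyrrolo[1,2-c][1,3,2]oxazaborole, 20 mol %], BH3·SMe2, THF, −30 °C; MeOH quench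
Reagents that add atoms: none
Why: Corey–Bakshi–Shibata reduction in which the α-methyl Z-alkenyl group is the large substituent and the allylic CH2 the small one, so the (R)-catalyst delivers hydride to give the S carbinol (target C3).

Step 11
Reactants: 17 (2Z,4S,6Z,9R)-1-(tert-butyldimethylsilyloxy)-3,7-dimethyl-9,10-bis(triethylsilyloxy)deca-2,6-dien-4-ol
Product: 18 (2Z,4S,6Z,9R)-1,4-bis(tert-butyldimethylsilyloxy)-3,7-dimethyl-9,10-bis(triethylsilyloxy)deca-2,6-diene
Conditions: t-BuMe2SiOTf, 2,6-lutidine, CH2Cl2, −78 °C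
Reagents that add atoms: tert-butyldimethylsilyl trifluoromethanesulfonate, CC(C)(C)[Si](C)(C)OS(=O)(=O)C(F)(F)F
Why: Silylation of the C3 hydroxyl, needed because a free Z-γ-hydroxy enal would later close to a lactol and aromatise to a furan.

Step 12
Reactants: 18 (2Z,4S,6Z,9R)-1,4-bis(tert-butyldimethylsilyloxy)-3,7-dimethyl-9,10-bis(triethylsilyloxy)deca-2,6-diene
Product: 19 (2R,4Z,7S,8Z)-7,10-bis(tert-butyldimethylsilyloxy)-4,8-dimethyl-2-(triethylsilyloxy)deca-4,8-dienal
Conditions: (COCl)2, DMSO, CH2Cl2, −78 → −35 °C; then Et3N, −78 → 0 °C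
Reagents that add atoms: none
Why: Under Swern conditions a primary triethylsilyl ether is cleaved and oxidised directly to the aldehyde, while the secondary triethylsilyl and both tert-butyldimethylsilyl ethers survive.

Step 13
Reactants: 19 (2R,4Z,7S,8Z)-7,10-bis(tert-butyldimethylsilyloxy)-4,8-dimethyl-2-(triethylsilyloxy)deca-4,8-dienal; 20 methyl acrylate
Product: 21 methyl (3RS,4R,6Z,9S,10Z)-9,12-bis(tert-butyldimethylsilyloxy)-3-hydroxy-6,10-dimethyl-2-methylidene-4-(triethylsilyloxy)dodeca-6,10-dienoate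
Conditions: 1,4-diazabicyclo[2.2.2]octane (1 equiv), methyl acrylate (excess), MeOH (cat.), 25 °C
Reagents that add atoms: none
Why: Morita–Baylis–Hillman reaction of the activated α-silyloxy aldehyde adds C11–C13 and the C12 ester; the new C7 carbinol is a mixture that does not matter because C7 is planarised in step 16.

Step 14
Reactants: 21 methyl (3RS,4R,6Z,9S,10Z)-9,12-bis(tert-butyldimethylsilyloxy)-3-hydroxy-6,10-dimethyl-2-methylidene-4-(triethylsilyloxy)dodeca-6,10-dienoate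
Product: 22 methyl (3RS,4R,6Z,9S,10Z)-9-(tert-butyldimethylsilyloxy)-3,4,12-trihydroxy-6,10-dimethyl-2-methylidenedodeca-6,10-dienoate
Conditions: camphor-10-sulfonic acid (0.2 equiv), MeOH/CH2Cl2 1:1, 0 °C
Reagents that add atoms: none
Why: Acid-catalysed methanolysis removes the primary allylic tert-butyldimethylsilyl ether and the secondary triethylsilyl ether much faster than the hindered secondary tert-butyldimethylsilyl ether at C3.

Step 15
Reactants: 22 methyl (3RS,4R,6Z,9S,10Z)-9-(tert-butyldimethylsilyloxy)-3,4,12-trihydroxy-6,10-dimethyl-2-methylidenedodeca-6,10-dienoate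
Product: 23 methyl (3RS,4R,6Z,9S,10Z)-9-(tert-butyldimethylsilyloxy)-3,4-dihydroxy-6,10-dimethyl-2-methylidene-12-oxododeca-6,10-dienoate
Conditions: [Cu(MeCN)4]OTf (5 mol %), 2,2'-bipyridine (5 mol %), TEMPO (2,2,6,6-tetramethylpiperidine-1-oxyl, 5 mol %), N-methylimidazole (10 mol %), air, MeCN, 25 °C
Reagents that add atoms: none
Why: Copper/TEMPO aerobic oxidation is selective for the primary allylic alcohol over the two secondary alcohols, does not cleave the 1,2-diol, and keeps the Z-enal geometry.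

Step 16
Reactants: 23 methyl (3RS,4R,6Z,9S,10Z)-9-(tert-butyldimethylsilyloxy)-3,4-dihydroxy-6,10-dimethyl-2-methylidene-12-oxododeca-6,10-dienoate
Product: 26 (3S,6S,7R,8R)-3-(tert-butyldimethylsilyloxy)-8-hydroxygermacra-1(10)Z,4Z,11(13)-trien-12,6-olide, via allylindium species 24 (not isolated), via hydroxy ester 25 (not isolated)
Conditions: Pd(PPh3)4 (10 mol %), InI (2.0 equiv), THF/H2O 20:1, 25 °C, 23 added over 12 h (final 2 mM)
Reagents that add atoms: none
Why: Proposed new method: zerovalent palladium ionises the Baylis–Hillman C7–OH of either C7 epimer to a 2-(methoxycarbonyl)-π-allyl complex, which monovalent indium converts into a nucleophilic allylindium bound at C13; the free 8-OH chelates indium and so holds C8 cis to C13 with its oxygen turned inward, C7 then adds to the tethered Z-enal through a six-membered chair transition state with the aldehyde substituent equatorial (6,7-syn, hence the cis-lactone, and the required 7R,8R relationship), and the indium alkoxide on O6 lactonises onto C12; the closest known reaction types are the intermolecular palladium/indium umpolung allylation of aldehydes with allylic alcohols, the palladium/diethylzinc umpolung macrocyclisation to ten-membered germacrene rings, and the Dreiding–Schmidt addition of 2-(alkoxycarbonyl)allyl metals giving cis α-methylene-γ-butyrolactones.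

Step 17
Reactants: 13 (Z)-4-(tert-butyldimethylsilyloxy)-2-methylbut-2-enal
Product: 27 (Z)-4-(tert-butyldimethylsilyloxy)-2-methylbut-2-enoic acid
Conditions: NaClO2, NaH2PO4, 2-methyl-2-butene, t-BuOH/H2O, 0 → 25 °C
Reagents that add atoms: sodium chlorite, [Na+].[O-]Cl=O
Why: Pinnick oxidation converts the enal to the acid without Z/E isomerisation, and the silyl ether prevents lactonisation to the butenolide.

Step 18
Reactants: 26 (3S,6S,7R,8R)-3-(tert-butyldimethylsilyloxy)-8-hydroxygermacra-1(10)Z,4Z,11(13)-trien-12,6-olide; 27 (Z)-4-(tert-butyldimethylsilyloxy)-2-methylbut-2-enoic acid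
Product: 29 (3S,6S,7R,8R)-3-(tert-butyldimethylsilyloxy)-8-[(Z)-4-(tert-butyldimethylsilyloxy)-2-methylbut-2-enoyloxy]germacra-1(10)Z,4Z,11(13)-trien-12,6-olide, via Yamaguchi mixed anhydride 28 (not isolated)
Conditions: 27, 2,4,6-Cl3C6H2COCl, Et3N, THF, 25 °C; then 26, 4-(dimethylamino)pyridine, toluene, 0 → 25 °C
Reagents that add atoms: none
Why: Yamaguchi esterification acylates the only free hydroxyl (C8) with retention at C8, and the short, cold exposure to the pyridine base limits Z to E isomerisation of the acyl group.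

Step 19
Reactants: 29 (3S,6S,7R,8R)-3-(tert-butyldimethylsilyloxy)-8-[(Z)-4-(tert-butyldimethylsilyloxy)-2-methylbut-2-enoyloxy]germacra-1(10)Z,4Z,11(13)-trien-12,6-olide
Product: 30 (1R,3S,6S,7R,8R,10S)-3-(tert-butyldimethylsilyloxy)-8-[(Z)-4-(tert-butyldimethylsilyloxy)-2-methylbut-2-enoyloxy]-1,10-epoxygermacra-4Z,11(13)-dien-12,6-olide
Conditions: mCPBA (1.05 equiv), NaHCO3, CH2Cl2, 0 °C
Reagents that add atoms: 3-chloroperbenzoic acid, OOC(=O)c1cccc(Cl)c1
Why: Prilezhaev epoxidation attacks only the 1(10)-alkene, the one electron-rich alkene (C4=C5 is flanked by two allylic C–O bonds, the other two are conjugated to carbonyls); stereospecific syn addition to the Z-alkene gives the cis-epoxide, and attack on the outer face of the conformer with the C3 and C8 oxygen substituents pseudo-equatorial is expected to give the 1R,10S isomer.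

Step 20
Reactants: 30 (1R,3S,6S,7R,8R,10S)-3-(tert-butyldimethylsilyloxy)-8-[(Z)-4-(tert-butyldimethylsilyloxy)-2-methylbut-2-enoyloxy]-1,10-epoxygermacra-4Z,11(13)-dien-12,6-olide
Product: 31 CNP0410854.1, (1R,3S,6S,7R,8R,10S)-1,10-epoxy-3-hydroxy-8-[(Z)-4-hydroxy-2-methylbut-2-enoyloxy]germacra-4Z,11(13)-dien-12,6-olide
Conditions: HF·pyridine, pyridine, THF, 0 → 25 °C
Reagents that add atoms: none
Why: Buffered fluoride desilylation removes both silyl ethers under conditions that spare the epoxide, the α-methylene lactone and the Z-γ-hydroxy enoate (which lactonises only under base).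

## Compound list

1 | 2-butyn-1-ol | CC#CCO | starting material
2 | sodium bis(2-methoxyethoxy)aluminate chelate of (Z)-but-2-en-1-olate, Al on C3 in a five-membered O–Al–C ring | CC1=CCO[Al-]1(OCCOC)OCCOC.[Na+] | intermediate
3 | (Z)-3-iodobut-2-en-1-ol | C/C(I)=C/CO | intermediate
4 | (S)-glycidol | OC[C@H]1CO1 | starting material
5 | (R)-triethyl(oxiran-2-ylmethoxy)silane | CC[Si](CC)(CC)OC[C@H]1CO1 | intermediate
6 | (E)-3-lithiobut-2-en-1-ol lithium alkoxide | C/C([Li])=C/CO[Li] | intermediate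
7 | (2R,4Z)-4-methyl-1-(triethylsilyloxy)hex-4-ene-2,6-diol | CC[Si](CC)(CC)OC[C@H](O)C/C(C)=C\CO | intermediate
8 | (2R,4Z)-6-chloro-4-methyl-1-(triethylsilyloxy)hex-4-en-2-ol | CC[Si](CC)(CC)OC[C@H](O)C/C(C)=C\CCl | intermediate
9 | (2R,4Z)-6-chloro-4-methyl-1,2-bis(triethylsilyloxy)hex-4-ene | CC[Si](CC)(CC)OC[C@H](O[Si](CC)(CC)CC)C/C(C)=C\CCl | intermediate
10 | 3-methylfuran-2(5H)-one | CC1=CCOC1=O | starting material
11 | (Z)-4-hydroxy-N-methoxy-N,2-dimethylbut-2-enamide (present as its chloromagnesium alkoxide) | CON(C)C(=O)/C(C)=C\CO | intermediate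
12 | (Z)-4-(tert-butyldimethylsilyloxy)-N-methoxy-N,2-dimethylbut-2-enamide | CON(C)C(=O)/C(C)=C\CO[Si](C)(C)C(C)(C)C | intermediate
13 | (Z)-4-(tert-butyldimethylsilyloxy)-2-methylbut-2-enal | O=C/C(C)=C\CO[Si](C)(C)C(C)(C)C | intermediate
14 | [(2Z,5R)-3-methyl-5,6-bis(triethylsilyloxy)hex-2-enyl]barium chloride | CC[Si](CC)(CC)OC[C@H](O[Si](CC)(CC)CC)C/C(C)=C\C[Ba]Cl | intermediate
15 | (2Z,4RS,6Z,9R)-1-(tert-butyldimethylsilyloxy)-3,7-dimethyl-9,10-bis(triethylsilyloxy)deca-2,6-dien-4-ol (C4 epimers) | CC[Si](CC)(CC)OC[C@H](O[Si](CC)(CC)CC)C/C(C)=C\CC(O)/C(C)=C\CO[Si](C)(C)C(C)(C)C | intermediate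
16 | (2Z,6Z,9R)-1-(tert-butyldimethylsilyloxy)-3,7-dimethyl-9,10-bis(triethylsilyloxy)deca-2,6-dien-4-one | CC[Si](CC)(CC)OC[C@H](O[Si](CC)(CC)CC)C/C(C)=C\CC(=O)/C(C)=C\CO[Si](C)(C)C(C)(C)C | intermediate
17 | (2Z,4S,6Z,9R)-1-(tert-butyldimethylsilyloxy)-3,7-dimethyl-9,10-bis(triethylsilyloxy)deca-2,6-dien-4-ol | CC[Si](CC)(CC)OC[C@H](O[Si](CC)(CC)CC)C/C(C)=C\C[C@H](O)/C(C)=C\CO[Si](C)(C)C(C)(C)C | intermediate
18 | (2Z,4S,6Z,9R)-1,4-bis(tert-butyldimethylsilyloxy)-3,7-dimethyl-9,10-bis(triethylsilyloxy)deca-2,6-diene | CC[Si](CC)(CC)OC[C@H](O[Si](CC)(CC)CC)C/C(C)=C\C[C@H](O[Si](C)(C)C(C)(C)C)/C(C)=C\CO[Si](C)(C)C(C)(C)C | intermediate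
19 | (2R,4Z,7S,8Z)-7,10-bis(tert-butyldimethylsilyloxy)-4,8-dimethyl-2-(triethylsilyloxy)deca-4,8-dienal | O=C[C@H](O[Si](CC)(CC)CC)C/C(C)=C\C[C@H](O[Si](C)(C)C(C)(C)C)/C(C)=C\CO[Si](C)(C)C(C)(C)C | intermediate
20 | methyl acrylate | C=CC(=O)OC | starting material
21 | methyl (3RS,4R,6Z,9S,10Z)-9,12-bis(tert-butyldimethylsilyloxy)-3-hydroxy-6,10-dimethyl-2-methylidene-4-(triethylsilyloxy)dodeca-6,10-dienoate (C3 epimers) | COC(=O)C(=C)C(O)[C@H](O[Si](CC)(CC)CC)C/C(C)=C\C[C@H](O[Si](C)(C)C(C)(C)C)/C(C)=C\CO[Si](C)(C)C(C)(C)C | intermediate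
22 | methyl (3RS,4R,6Z,9S,10Z)-9-(tert-butyldimethylsilyloxy)-3,4,12-trihydroxy-6,10-dimethyl-2-methylidenedodeca-6,10-dienoate (C3 epimers) | COC(=O)C(=C)C(O)[C@H](O)C/C(C)=C\C[C@H](O[Si](C)(C)C(C)(C)C)/C(C)=C\CO | intermediate
23 | methyl (3RS,4R,6Z,9S,10Z)-9-(tert-butyldimethylsilyloxy)-3,4-dihydroxy-6,10-dimethyl-2-methylidene-12-oxododeca-6,10-dienoate (C3 epimers) | COC(=O)C(=C)C(O)[C@H](O)C/C(C)=C\C[C@H](O[Si](C)(C)C(C)(C)C)/C(C)=C\C=O | intermediate
24 | methyl (2Z,4R,6Z,9S,10Z)-9-(tert-butyldimethylsilyloxy)-4-hydroxy-2-[(hydroxy)(iodo)indiganylmethyl]-6,10-dimethyl-12-oxododeca-2,6,10-trienoate | COC(=O)/C(C[In](I)O)=C/[C@H](O)C/C(C)=C\C[C@H](O[Si](C)(C)C(C)(C)C)/C(C)=C\C=O | intermediate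
25 | methyl (3S,6S,7R,8R)-3-(tert-butyldimethylsilyloxy)-6,8-dihydroxygermacra-1(10)Z,4Z,11(13)-trien-12-oate | COC(=O)C(=C)[C@H]1[C@@H](O)/C=C(/C)[C@@H](O[Si](C)(C)C(C)(C)C)C/C=C(/C)C[C@H]1O | intermediate
26 | (3S,6S,7R,8R)-3-(tert-butyldimethylsilyloxy)-8-hydroxygermacra-1(10)Z,4Z,11(13)-trien-12,6-olide | C=C1C(=O)O[C@H]2/C=C(/C)[C@@H](O[Si](C)(C)C(C)(C)C)C/C=C(/C)C[C@@H](O)[C@@H]12 | intermediate
27 | (Z)-4-(tert-butyldimethylsilyloxy)-2-methylbut-2-enoic acid | OC(=O)/C(C)=C\CO[Si](C)(C)C(C)(C)C | intermediate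
28 | (Z)-4-(tert-butyldimethylsilyloxy)-2-methylbut-2-enoic 2,4,6-trichlorobenzoic anhydride | O=C(OC(=O)/C(C)=C\CO[Si](C)(C)C(C)(C)C)c1c(Cl)cc(Cl)cc1Cl | intermediate
29 | (3S,6S,7R,8R)-3-(tert-butyldimethylsilyloxy)-8-[(Z)-4-(tert-butyldimethylsilyloxy)-2-methylbut-2-enoyloxy]germacra-1(10)Z,4Z,11(13)-trien-12,6-olide | C=C1C(=O)O[C@H]2/C=C(/C)[C@@H](O[Si](C)(C)C(C)(C)C)C/C=C(/C)C[C@@H](OC(=O)/C(C)=C\CO[Si](C)(C)C(C)(C)C)[C@@H]12 | intermediate
30 | (1R,3S,6S,7R,8R,10S)-3-(tert-butyldimethylsilyloxy)-8-[(Z)-4-(tert-butyldimethylsilyloxy)-2-methylbut-2-enoyloxy]-1,10-epoxygermacra-4Z,11(13)-dien-12,6-olide | C=C1C(=O)O[C@H]2/C=C(/C)[C@@H](O[Si](C)(C)C(C)(C)C)C[C@H]3O[C@@]3(C)C[C@@H](OC(=O)/C(C)=C\CO[Si](C)(C)C(C)(C)C)[C@@H]12 | intermediate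
31 | CNP0410854.1, (1R,3S,6S,7R,8R,10S)-1,10-epoxy-3-hydroxy-8-[(Z)-4-hydroxy-2-methylbut-2-enoyloxy]germacra-4Z,11(13)-dien-12,6-olide | C=C1C(=O)O[C@H]2/C=C(/C)[C@@H](O)C[C@H]3O[C@@]3(C)C[C@@H](OC(=O)/C(C)=C\CO)[C@@H]12 | target

## Step count and risks

Total steps: 20. Longest linear sequence: 16 steps (1 → 3 → 7 → 8 → 9 → 15 → 16 → 17 → 18 → 19 → 21 → 22 → 23 → 26 → 29 → 30 → 31; steps 1, 3, 4, 5, 8–16, 18–20).

Most likely to fail, first: step 16. The umpolung ring closure is unprecedented for a ten-membered ring and for a Baylis–Hillman diol. It could give oligomers, a 2,5-dihydrofuran by O-attack of the 8-OH on the π-allyl, the 12,8-lactone, E-enal-derived products, or the 7,8-epimeric series if chelation does not control the face. The fallback sets out from 21 and returns at 26. SN2' bromination of 21 (N-bromosuccinimide, Me2S) gives methyl (2Z,4R,6Z,9S,10Z)-2-(bromomethyl)-9,12-bis(tert-butyldimethylsilyloxy)-6,10-dimethyl-4-(triethylsilyloxy)dodeca-2,6,10-trienoate F1. Methanolysis with camphorsulfonic acid gives the bromo diol F2, and MnO2 oxidation gives the bromo enal F3. F3 is closed by the stoichiometric Nozaki–Hiyama–Kishi-type Barbier reaction (CrCl2, THF/DMF, high dilution), where the allylchromium from the Z-bromide again favours the syn adduct and lactonises to 26.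

Second: step 19. The face of epoxidation is set only by the conformation of the Z,Z-cyclodecadiene and cannot be predicted with confidence. The fallback sets out from 26 and returns at 30. While the 8-OH is still free it is used as a homoallylic directing group (VO(acac)2, t-BuOOH, CH2Cl2), which delivers oxygen to the 1(10)-alkene face syn to that hydroxyl and gives (1R,3S,6S,7R,8R,10S)-3-(tert-butyldimethylsilyloxy)-1,10-epoxy-8-hydroxygermacra-4Z,11(13)-dien-12,6-olide F4. Yamaguchi acylation of F4 with 27 then gives 30.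

Third: step 8. Rieke barium must insert cleanly into a functionalised allylic chloride and add α-selectively to a base-sensitive Z-enal. The fallback sets out from 9 and 12 and returns at 16, replacing the carbonyl allylation by a sulfone acylation. Displacement of chloride in 9 (PhSO2Na, DMF) gives the allylic sulfone F5, (2R,4Z)-4-methyl-6-(phenylsulfonyl)-1,2-bis(triethylsilyloxy)hex-4-ene. Its α-sulfonyl carbanion (2 equiv LiN(i-Pr)2, THF, −78 °C) is acylated at the α-carbon by Weinreb amide 12 to give the β-keto sulfone F6. Reductive desulfonylation (SmI2, THF/MeOH, −78 °C) with kinetic α-protonation of the dienolate then gives enone 16 directly, which also bypasses step 9.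

## Further compounds

F1 | step 16 | methyl (2Z,4R,6Z,9S,10Z)-2-(bromomethyl)-9,12-bis(tert-butyldimethylsilyloxy)-6,10-dimethyl-4-(triethylsilyloxy)dodeca-2,6,10-trienoate | COC(=O)/C(CBr)=C/[C@H](O[Si](CC)(CC)CC)C/C(C)=C\C[C@H](O[Si](C)(C)C(C)(C)C)/C(C)=C\CO[Si](C)(C)C(C)(C)C
F2 | step 16 | methyl (2Z,4R,6Z,9S,10Z)-2-(bromomethyl)-9-(tert-butyldimethylsilyloxy)-4,12-dihydroxy-6,10-dimethyldodeca-2,6,10-trienoate | COC(=O)/C(CBr)=C/[C@H](O)C/C(C)=C\C[C@H](O[Si](C)(C)C(C)(C)C)/C(C)=C\CO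
F3 | step 16 | methyl (2Z,4R,6Z,9S,10Z)-2-(bromomethyl)-9-(tert-butyldimethylsilyloxy)-4-hydroxy-6,10-dimethyl-12-oxododeca-2,6,10-trienoate | COC(=O)/C(CBr)=C/[C@H](O)C/C(C)=C\C[C@H](O[Si](C)(C)C(C)(C)C)/C(C)=C\C=O
F4 | step 19 | (1R,3S,6S,7R,8R,10S)-3-(tert-butyldimethylsilyloxy)-1,10-epoxy-8-hydroxygermacra-4Z,11(13)-dien-12,6-olide | C=C1C(=O)O[C@H]2/C=C(/C)[C@@H](O[Si](C)(C)C(C)(C)C)C[C@H]3O[C@@]3(C)C[C@@H](O)[C@@H]12
F5 | step 8 | (2R,4Z)-4-methyl-6-(phenylsulfonyl)-1,2-bis(triethylsilyloxy)hex-4-ene | CC[Si](CC)(CC)OC[C@H](O[Si](CC)(CC)CC)C/C(C)=C\CS(=O)(=O)c1ccccc1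
F6 | step 8 | (2Z,6Z,9R)-1-(tert-butyldimethylsilyloxy)-3,7-dimethyl-5-(phenylsulfonyl)-9,10-bis(triethylsilyloxy)deca-2,6-dien-4-one (C5 epimers) | CC[Si](CC)(CC)OC[C@H](O[Si](CC)(CC)CC)C/C(C)=C\C(C(=O)/C(C)=C\CO[Si](C)(C)C(C)(C)C)S(=O)(=O)c1ccccc1
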